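Late in both earlier runs, at 2.50 min, the readings of Q and G add up to nearly the same share of the E charged: 62.0 % on Thursday and 61.0 % on Saturday.

| flask | E | D | Z | remark | time |
|---|---|---|---|---|---|
| Thursday's | 10 mM | 10 mM | 0.70 mM | run made earlier |  |
| Saturday's | 10 mM | 10 mM | 1.1 mM | run made earlier |  |
| flask | 10 mM | 10.0 mM | 0.50 mM |  | 2.5 min |

- Thursday's (time / min: Q / %, G / %): 0.200: 4, 3; 0.417: 3, 2; 0.667: 11, 7; 1.33: 27, 12; 2.50: 41, 21
- Saturday's (time / min: Q / %, G / %): 0.200: 0, 0; 0.417: 8, 3; 0.667: 9, 3; 1.33: 22, 9; 2.50: 43, 18

(each reading ± 2 percentage points)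

- Q at 2.5 min, in percent of the E charged
- concentration of G in solution at 2.5 min, in percent of saturation

- solid, in amounts per volume of the solution: E
- at the start none of E is in solution
- G is what E becomes in solution
- G means what is dissolved; the solid is not counted in it

That sits oddly with the charges. Saturday's run held 1.57 times Thursday's Z, yet its last Q reading is higher by just 2 percentage points, which is the size of one standard deviation (2 points). We clear this up by counting the sum: G read 3 points lower on Saturday, so the readings of the two runs differ in the split between G and Q, while their sums lie within 1 point of each other. The mean of the two sums, 61.5 %, is what we carry: the supply, Q plus G at that time as a share of the E charged. Our flask has the same E and D but less Z, so we expect this supply again, with G somewhat above Thursday's reading and Q therefore somewhat below 40.5 %.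

The forecast gives Q 37 % (30 % to 42 %) and G at 25 % of saturation (12 % to 50 %), reasoning that “saturation must lie well above that”.

The flask gives Q 37.6 % and G at 41.8 % of saturation, 17 points above the forecast; Q plus G is 62.3 %, against the supply of 61.5 %.

    J ⇌ Z + Q (K = 0.00440 M, k = 0.400 s⁻¹)
    D + X ⇌ J (K = 62.0 M⁻¹, k = 54.0 M⁻¹ s⁻¹)
    G + Z ⇌ X (K = 2400 M⁻¹, k = 1900 M⁻¹ s⁻¹)
    E ⇌ G, rate k4*(cs4 - [G]) while solid is left; crystals form when [G] > cs4 (solubility = 5.90 mM, k = 0.00980 s⁻¹)

In this flask solid E lasted, with 33.4 % still undissolved at 2.50 min, dissolving ran on, and at that time G's half-life by the forward step with Z alone was 0.10 min, short against the run. At 2.50 min X was the resting state, at 67.0 % of the catalyst charged, while D + X to J and J to Z + Q built up Q. In the neighbour flask with 25 mM of D, the supply puts Q just under 61.5 % once G is drawn down. The computed Q is 58.9 % with G at 13.0 %, so their sum, 71.9 %, stands above the supply.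

The readings were computed for substances that don't exist.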